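**Retrosynthetic overview**

1. Ring C is made last: O1–C2 by cyclodehydration and C2–C3 by C-acylation of a ring A ω-(methoxymethoxy)acetophenone with a ring B acid chloride.
2. The strategy rests on ring A, a phloroglucinol ring whose C8 lies between the C7 oxygen and the C8a oxygen (O1), para to the C5 oxygen, and carries the quaternary carbon of the 1,1-dimethylallyl group. Cutting C8–C8a, C6–C7 and C4a–C8a leads to a 3-alkoxycyclobutenone and a siloxyalkyne that already holds the quaternary carbon, and leaves the three oxygens different (C8a–OH free, C7–OTIPS, C5–OMe), so that only C4a can be formylated.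
3. Ring B with its fused dihydropyran (ring D) comes from 3,4-dihydroxybenzaldehyde: propargyl ether Claisen rearrangement and hydrogenation (ring D), bromination para to the protected C5' oxygen, prenylation at C2', oxidation to the acid.
4. Order of ring formation: ring A (benzannulation) and, in a separate branch, ring D on the ring B arene; then ring C; three deprotections end the route.

Key step: step 4

**Remarks**

- The alkoxy group on the cyclobutenone is chosen as methoxy (step 3). A chelated 5-O-methyl group can be removed at the end with MgI2 under conditions that should leave the prenyl group, the 1,1-dimethylallyl group and the 2,2-dimethylchromane alone. A non-chelated aryl methyl ether could not be removed so mildly, which is why ring B starts from the free catechol aldehyde.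
- Flavone numbering is used for rings A and C, chromane numbering for the ring B/D building blocks (chromane C6 = C1', C5 = C2', C8 = C5'). The target has no stereocentre; the stereogenic atoms of 9, 14 and 26 are formed without control and are erased again.
- Assumed commercial: 1, 6, 16, 3-chloro-3-methylbut-1-yne, tributyl[(methoxymethoxy)methyl]stannane and tributyl(3-methylbut-2-en-1-yl)stannane.

**Route**

Step 1
Reactants: 1 2,2-dimethylbut-3-enoic acid
Product: 2 ethyl 2,2-dimethylbut-3-enoate
Conditions: EtI, K2CO3, DMF, rt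
Reagents that add atoms: iodoethane, CCI
Why: O-alkylation of the carboxylate (SN2 esterification) is not slowed by the α-quaternary carbon, which would hamper an acid-catalysed esterification.

Step 2
Reactants: 2 ethyl 2,2-dimethylbut-3-enoate
Product: 5 (3,3-dimethylpent-4-en-1-yn-1-yloxy)triisopropylsilane, via dibromoketone enolate 3 (not isolated), via lithium ynolate 4 (not isolated)
Conditions: CH2Br2, lithium 2,2,6,6-tetramethylpiperidide, THF, −78 °C; 2; LiN(SiMe3)2; n-BuLi, −78 → 0 °C; TIPSCl, −78 °C → rt
Reagents that add atoms: dibromomethane, BrCBr; chlorotriisopropylsilane, CC(C)[Si](Cl)(C(C)C)C(C)C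
Why: Kowalski ester homologation, in which LiCHBr2 adds to the ester, enolate 3 undergoes bromine–lithium exchange and 1,2-shift of the tertiary alkyl group to give ynolate 4, and the bulky chlorosilane then silylates 4 on oxygen.

Step 3
Reactants: 6 3-ethoxycyclobut-2-en-1-one
Product: 7 3-methoxycyclobut-2-en-1-one
Conditions: TsOH·H2O (cat.), MeOH (large excess), rt; NaHCO3; distillation
Reagents that add atoms: methanol, CO
Why: Acid-catalysed addition–elimination at C3 (transetherification of a vinylogous ester, as squarate-type cyclobutenone esters undergo in alcohols) should exchange ethoxy for methoxy under mass action of the solvent.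

Step 4
Reactants: 5 (3,3-dimethylpent-4-en-1-yn-1-yloxy)triisopropylsilane; 7 3-methoxycyclobut-2-en-1-one
Product: 12 5-methoxy-2-(2-methylbut-3-en-2-yl)-3-(triisopropylsilyloxy)phenol, via vinylketene 8 (not isolated), via vinylcyclobutenone 9 (not isolated), via dienylketene 10 (not isolated), via cyclohexadienone 11 (not isolated)
Conditions: 7 (1.3 equiv), toluene, 80 °C, then 110 °C, sealed vessel, argon
Reagents that add atoms: none
Why: Danheiser benzannulation: thermal 4π electrocyclic opening of 7 gives vinylketene 8, whose ketene C=C adds [2+2] to the electron-rich triple bond of 5 to give 4-vinylcyclobutenone 9; a second 4π opening gives (E)-dienylketene 10, which closes to dienone 11 and tautomerises to phenol 12. The closest known reaction type is the benzannulation of alkyl- and aryl-substituted cyclobutenones with trialkylsiloxyalkynes to give resorcinol monosilyl ethers. Ring A is closed by thermal disrotatory 6π electrocyclisation (C4a–C8a, flavone numbering) after C8–C8a and C6–C7 have been made in the [2+2] step, and the opening of two four-membered rings together with aromatisation drives the cascade. No stereocentre remains, because the ring carbon of 9 that carries the methoxyvinyl group is formed racemic and becomes sp2 in 10. The step needs the quaternary carbon to end next to the new hydroxyl, and the polarisation of the siloxyalkyne secures this: its nucleophilic carbon (β to oxygen, bearing the 1,1-dimethylallyl group) bonds to the electrophilic central carbon of the ketene, and the oxygen-bearing carbon bonds to the ketene terminus. The ketene should prefer the oxygen-activated alkyne over the isolated vinyl group, and the hindered surroundings of the hydroxyl in 12 should limit its acylation by excess 8.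

Step 5
Reactants: 12 5-methoxy-2-(2-methylbut-3-en-2-yl)-3-(triisopropylsilyloxy)phenol
Product: 13 2-hydroxy-6-methoxy-3-(2-methylbut-3-en-2-yl)-4-(triisopropylsilyloxy)benzaldehyde
Conditions: MgCl2, Et3N, (CH2O)n, MeCN, reflux; dilute aq. HCl
Reagents that add atoms: paraformaldehyde (formaldehyde), C=O
Why: Casnati–Skattebøl ortho-formylation, in which the magnesium phenoxide delivers formaldehyde to the only free ortho carbon (C4a, between OH and OMe) and a second formaldehyde oxidises the benzylic alkoxide by hydride transfer, a process that tolerates a tertiary alkyl group at the other ortho position.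

Step 6
Reactants: 13 2-hydroxy-6-methoxy-3-(2-methylbut-3-en-2-yl)-4-(triisopropylsilyloxy)benzaldehyde
Product: 14 1-[2-hydroxy-6-methoxy-3-(2-methylbut-3-en-2-yl)-4-(triisopropylsilyloxy)phenyl]-2-(methoxymethoxy)ethan-1-ol (racemic)
Conditions: Bu3SnCH2OCH2OMe (2.3 equiv), n-BuLi, THF, −78 °C; 13, −78 → −40 °C; H2O
Reagents that add atoms: tributyl[(methoxymethoxy)methyl]stannane, CCCC[Sn](CCCC)(CCCC)COCOC
Why: Tin–lithium exchange gives (methoxymethoxy)methyllithium, of which one equivalent deprotonates the phenol and the next adds 1,2 to the aldehyde (organolithium addition); the carbinol stereocentre is formed without control and is removed in step 7.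

Step 7
Reactants: 14 1-[2-hydroxy-6-methoxy-3-(2-methylbut-3-en-2-yl)-4-(triisopropylsilyloxy)phenyl]-2-(methoxymethoxy)ethan-1-ol (racemic)
Product: 15 1-[2-hydroxy-6-methoxy-3-(2-methylbut-3-en-2-yl)-4-(triisopropylsilyloxy)phenyl]-2-(methoxymethoxy)ethan-1-one
Conditions: activated MnO2 (excess), CH2Cl2, rt
Reagents that add atoms: none
Why: Benzylic alcohol oxidation with MnO2 is selective for the benzylic carbinol and should leave the phenol, both alkenes, the acetal and the aryl silyl ether untouched, the product being stabilised by the OH···O=C hydrogen bond.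

Step 8
Reactants: 16 3,4-dihydroxybenzaldehyde
Product: 17 3-hydroxy-4-[(2-methylbut-3-yn-2-yl)oxy]benzaldehyde
Conditions: 3-chloro-3-methylbut-1-yne (1.2 equiv), K2CO3 (1.1 equiv), KI, CuI (cat.), DMF, 60 °C, N2
Reagents that add atoms: 3-chloro-3-methylbut-1-yne, C#CC(C)(C)Cl
Why: Regioselective phenol O-alkylation: one equivalent of base ionises the more acidic 4-OH (para to the formyl group), and this phenoxide is alkylated by the copper-activated tertiary propargylic chloride.

Step 9
Reactants: 17 3-hydroxy-4-[(2-methylbut-3-yn-2-yl)oxy]benzaldehyde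
Product: 18 8-hydroxy-2,2-dimethyl-2H-chromene-6-carbaldehyde
Conditions: N,N-diethylaniline, 190 °C, N2
Reagents that add atoms: none
Why: Aryl propargyl ether Claisen rearrangement to the only free ortho carbon (the other carries OH), followed by 1,5-hydrogen shift and oxa-6π electrocyclisation, closes ring D as the 2,2-dimethylchromene.

Step 10
Reactants: 18 8-hydroxy-2,2-dimethyl-2H-chromene-6-carbaldehyde
Product: 19 8-(methoxymethoxy)-2,2-dimethyl-2H-chromene-6-carbaldehyde
Conditions: MOMCl, i-Pr2NEt, CH2Cl2, 0 °C → rt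
Reagents that add atoms: chloromethyl methyl ether, COCCl
Why: Phenol O-alkylation to the MOM acetal gives a base-stable protecting group that is removable by mild acid and also serves as the para-directing alkoxy group for step 12.

Step 11
Reactants: 19 8-(methoxymethoxy)-2,2-dimethyl-2H-chromene-6-carbaldehyde
Product: 20 8-(methoxymethoxy)-2,2-dimethylchromane-6-carbaldehyde
Conditions: H2 (1 atm), 5% Pd/C, Ph2S (cat.), EtOAc, rt
Reagents that add atoms: none
Why: Catalytic hydrogenation saturates the cis-disubstituted styrenic C3=C4 bond, and the sulfide-poisoned catalyst should keep the aryl aldehyde from being reduced.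

Step 12
Reactants: 20 8-(methoxymethoxy)-2,2-dimethylchromane-6-carbaldehyde
Product: 21 5-bromo-8-(methoxymethoxy)-2,2-dimethylchromane-6-carbaldehyde
Conditions: NBS, DMF, 0 °C → rt, dark
Reagents that add atoms: N-bromosuccinimide, O=C1CCC(=O)N1Br
Why: Electrophilic aromatic bromination should go to C5, para to the OMOM group and ortho to the ring D methylene (the pattern of 6-bromination of 3,4-dialkoxybenzaldehydes), while C7 is squeezed between CHO and OMOM, and NBS keeps the medium free of HBr so that the acetal survives.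

Step 13
Reactants: 21 5-bromo-8-(methoxymethoxy)-2,2-dimethylchromane-6-carbaldehyde
Product: 22 8-(methoxymethoxy)-2,2-dimethyl-5-(3-methylbut-2-en-1-yl)chromane-6-carbaldehyde
Conditions: tributyl(3-methylbut-2-en-1-yl)stannane, Pd(PPh3)4 (5 mol%), DMF, 100 °C
Reagents that add atoms: tributyl(3-methylbut-2-en-1-yl)stannane, CC(C)=CC[Sn](CCCC)(CCCC)CCCC
Why: Stille coupling, in which the ortho-formyl group assists oxidative addition and the allylpalladium intermediate should reductively eliminate at its less hindered primary terminus to give the linear prenyl group, the aldehyde being inert to the neutral stannane.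

Step 14
Reactants: 22 8-(methoxymethoxy)-2,2-dimethyl-5-(3-methylbut-2-en-1-yl)chromane-6-carbaldehyde
Product: 23 8-(methoxymethoxy)-2,2-dimethyl-5-(3-methylbut-2-en-1-yl)chromane-6-carboxylic acid
Conditions: NaClO2, NaH2PO4, 2-methylbut-2-ene (excess), t-BuOH/H2O, rt
Reagents that add atoms: sodium chlorite, [Na+].[O-]Cl=O
Why: Pinnick oxidation converts the aldehyde to the acid at buffered pH, and the large excess of 2-methylbut-2-ene scavenges HOCl and so protects the prenyl group.

Step 15
Reactants: 15 1-[2-hydroxy-6-methoxy-3-(2-methylbut-3-en-2-yl)-4-(triisopropylsilyloxy)phenyl]-2-(methoxymethoxy)ethan-1-one; 23 8-(methoxymethoxy)-2,2-dimethyl-5-(3-methylbut-2-en-1-yl)chromane-6-carboxylic acid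
Product: 26 1-[2-hydroxy-6-methoxy-3-(2-methylbut-3-en-2-yl)-4-(triisopropylsilyloxy)phenyl]-2-(methoxymethoxy)-3-[8-(methoxymethoxy)-2,2-dimethyl-5-(3-methylbut-2-en-1-yl)chroman-6-yl]propane-1,3-dione, via acid chloride 24 (not isolated), via dilithium dianion 25 (not isolated)
Conditions: 23, 1-chloro-N,N,2-trimethylprop-1-en-1-amine, CH2Cl2, 0 °C → rt (to 24); 15, LiN(SiMe3)2 (3.2 equiv), THF, −78 °C (to 25); 24 added, −78 °C → rt; AcOH
Reagents that add atoms: none
Why: The α-chloroenamine makes acid chloride 24 without HCl, and the chelated dianion 25 (phenoxide plus Z-enolate) is C-acylated in a Claisen-type acylation (the direct variant of the Baker–Venkataraman route), any O-aroyl ester rearranging to the same diketone under the excess base; the central carbon of 26 is stereogenic but labile and becomes sp2 in step 16.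

Step 16
Reactants: 26 1-[2-hydroxy-6-methoxy-3-(2-methylbut-3-en-2-yl)-4-(triisopropylsilyloxy)phenyl]-2-(methoxymethoxy)-3-[8-(methoxymethoxy)-2,2-dimethyl-5-(3-methylbut-2-en-1-yl)chroman-6-yl]propane-1,3-dione
Product: 28 3-hydroxy-2-[8-hydroxy-2,2-dimethyl-5-(3-methylbut-2-en-1-yl)chroman-6-yl]-5-methoxy-8-(2-methylbut-3-en-2-yl)-7-(triisopropylsilyloxy)-4H-chromen-4-one, via bis-MOM flavone 27 (not isolated)
Conditions: 3 M aq. HCl, MeOH/THF, 50 °C
Reagents that add atoms: none
Why: Acid-catalysed cyclodehydration of the 2-hydroxyaryl 1,3-diketone closes ring C (attack of the C8a hydroxyl on the ring B carbonyl, then loss of water) and the same acid transfers both MOM groups to methanol, while dilute acid at 50 °C should neither protonate the monosubstituted vinyl group nor affect the prenyl group, which has no neighbouring hydroxyl, nor cleave the aryl TIPS ether.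

Step 17
Reactants: 28 3-hydroxy-2-[8-hydroxy-2,2-dimethyl-5-(3-methylbut-2-en-1-yl)chroman-6-yl]-5-methoxy-8-(2-methylbut-3-en-2-yl)-7-(triisopropylsilyloxy)-4H-chromen-4-one
Product: 29 3,5-dihydroxy-2-[8-hydroxy-2,2-dimethyl-5-(3-methylbut-2-en-1-yl)chroman-6-yl]-8-(2-methylbut-3-en-2-yl)-7-(triisopropylsilyloxy)-4H-chromen-4-one
Conditions: MgI2·OEt2 (4 equiv), THF, 60 °C; H2O
Reagents that add atoms: none
Why: Chelation-assisted demethylation, in which magnesium bound between C4=O and the 5-OMe oxygen activates only this methyl group for SN2 attack by iodide, a method suited to prenylated 5-methoxyflavonoids that should leave ring D, both allylic side chains and the silyl ether alone.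

Step 18
Reactants: 29 3,5-dihydroxy-2-[8-hydroxy-2,2-dimethyl-5-(3-methylbut-2-en-1-yl)chroman-6-yl]-8-(2-methylbut-3-en-2-yl)-7-(triisopropylsilyloxy)-4H-chromen-4-one
Product: 30 Broussoflavonol E
Conditions: Bu4NF, AcOH (1:1), THF, 0 °C → rt, argon
Reagents that add atoms: none
Why: Fluoride-mediated cleavage of the aryl silyl ether frees the 7-OH, and buffering with acetic acid should keep the polyphenolic flavonol from base-promoted autoxidation.

**Compound list**

1 | 2,2-dimethylbut-3-enoic acid | C=CC(C)(C)C(=O)O | starting material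
2 | ethyl 2,2-dimethylbut-3-enoate | C=CC(C)(C)C(=O)OCC | intermediate
3 | lithium 1,1-dibromo-3,3-dimethylpenta-1,4-dien-2-olate | [Li+].[O-]C(=C(Br)Br)C(C)(C)C=C | intermediate (not isolated)
4 | lithium 3,3-dimethylpent-4-en-1-yn-1-olate | [Li+].[O-]C#CC(C)(C)C=C | intermediate (not isolated)
5 | (3,3-dimethylpent-4-en-1-yn-1-yloxy)triisopropylsilane | C=CC(C)(C)C#CO[Si](C(C)C)(C(C)C)C(C)C | intermediate
6 | 3-ethoxycyclobut-2-en-1-one | CCOC1=CC(=O)C1 | starting material
7 | 3-methoxycyclobut-2-en-1-one | COC1=CC(=O)C1 | intermediate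
8 | 3-methoxybuta-1,3-dien-1-one | C=C(OC)C=C=O | intermediate (not isolated)
9 | 4-(1-methoxyethenyl)-2-(2-methylbut-3-en-2-yl)-3-(triisopropylsilyloxy)cyclobut-2-en-1-one (racemic) | C=CC(C)(C)C1=C(O[Si](C(C)C)(C(C)C)C(C)C)C(C(=C)OC)C1=O | intermediate (not isolated)
10 | (3E)-5-methoxy-2-(2-methylbut-3-en-2-yl)-3-(triisopropylsilyloxy)hexa-1,3,5-trien-1-one | O=C=C(C(C)(C)C=C)/C(O[Si](C(C)C)(C(C)C)C(C)C)=C\C(OC)=C | intermediate (not isolated)
11 | 5-methoxy-2-(2-methylbut-3-en-2-yl)-3-(triisopropylsilyloxy)cyclohexa-2,4-dien-1-one | O=C1CC(OC)=CC(O[Si](C(C)C)(C(C)C)C(C)C)=C1C(C)(C)C=C | intermediate (not isolated)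
12 | 5-methoxy-2-(2-methylbut-3-en-2-yl)-3-(triisopropylsilyloxy)phenol | C=CC(C)(C)c1c(O)cc(OC)cc1O[Si](C(C)C)(C(C)C)C(C)C | intermediate
13 | 2-hydroxy-6-methoxy-3-(2-methylbut-3-en-2-yl)-4-(triisopropylsilyloxy)benzaldehyde | C=CC(C)(C)c1c(O)c(C=O)c(OC)cc1O[Si](C(C)C)(C(C)C)C(C)C | intermediate
14 | 1-[2-hydroxy-6-methoxy-3-(2-methylbut-3-en-2-yl)-4-(triisopropylsilyloxy)phenyl]-2-(methoxymethoxy)ethan-1-ol (racemic) | C=CC(C)(C)c1c(O)c(C(O)COCOC)c(OC)cc1O[Si](C(C)C)(C(C)C)C(C)C | intermediate
15 | 1-[2-hydroxy-6-methoxy-3-(2-methylbut-3-en-2-yl)-4-(triisopropylsilyloxy)phenyl]-2-(methoxymethoxy)ethan-1-one | C=CC(C)(C)c1c(O)c(C(=O)COCOC)c(OC)cc1O[Si](C(C)C)(C(C)C)C(C)C | intermediate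
16 | 3,4-dihydroxybenzaldehyde | O=Cc1ccc(O)c(O)c1 | starting material
17 | 3-hydroxy-4-[(2-methylbut-3-yn-2-yl)oxy]benzaldehyde | C#CC(C)(C)Oc1ccc(C=O)cc1O | intermediate
18 | 8-hydroxy-2,2-dimethyl-2H-chromene-6-carbaldehyde | CC1(C)C=Cc2cc(C=O)cc(O)c2O1 | intermediate
19 | 8-(methoxymethoxy)-2,2-dimethyl-2H-chromene-6-carbaldehyde | COCOc1cc(C=O)cc2C=CC(C)(C)Oc12 | intermediate
20 | 8-(methoxymethoxy)-2,2-dimethylchromane-6-carbaldehyde | COCOc1cc(C=O)cc2CCC(C)(C)Oc12 | intermediate
21 | 5-bromo-8-(methoxymethoxy)-2,2-dimethylchromane-6-carbaldehyde | COCOc1cc(C=O)c(Br)c2CCC(C)(C)Oc12 | intermediate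
22 | 8-(methoxymethoxy)-2,2-dimethyl-5-(3-methylbut-2-en-1-yl)chromane-6-carbaldehyde | COCOc1cc(C=O)c(CC=C(C)C)c2CCC(C)(C)Oc12 | intermediate
23 | 8-(methoxymethoxy)-2,2-dimethyl-5-(3-methylbut-2-en-1-yl)chromane-6-carboxylic acid | COCOc1cc(C(=O)O)c(CC=C(C)C)c2CCC(C)(C)Oc12 | intermediate
24 | 8-(methoxymethoxy)-2,2-dimethyl-5-(3-methylbut-2-en-1-yl)chromane-6-carbonyl chloride | COCOc1cc(C(=O)Cl)c(CC=C(C)C)c2CCC(C)(C)Oc12 | intermediate (not isolated)
25 | dilithium salt of 15 (phenoxide and Z-enolate) | [Li+].[Li+].C=CC(C)(C)c1c([O-])c(/C([O-])=C/OCOC)c(OC)cc1O[Si](C(C)C)(C(C)C)C(C)C | intermediate (not isolated)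
26 | 1-[2-hydroxy-6-methoxy-3-(2-methylbut-3-en-2-yl)-4-(triisopropylsilyloxy)phenyl]-2-(methoxymethoxy)-3-[8-(methoxymethoxy)-2,2-dimethyl-5-(3-methylbut-2-en-1-yl)chroman-6-yl]propane-1,3-dione (keto–enol mixture, central carbon labile) | C=CC(C)(C)c1c(O)c(C(=O)C(OCOC)C(=O)c2cc(OCOC)c3OC(C)(C)CCc3c2CC=C(C)C)c(OC)cc1O[Si](C(C)C)(C(C)C)C(C)C | intermediate
27 | 5-methoxy-3-(methoxymethoxy)-2-[8-(methoxymethoxy)-2,2-dimethyl-5-(3-methylbut-2-en-1-yl)chroman-6-yl]-8-(2-methylbut-3-en-2-yl)-7-(triisopropylsilyloxy)-4H-chromen-4-one | C=CC(C)(C)c1c(O[Si](C(C)C)(C(C)C)C(C)C)cc(OC)c2c(=O)c(OCOC)c(-c3cc(OCOC)c4c(c3CC=C(C)C)CCC(C)(C)O4)oc12 | intermediate (not isolated)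
28 | 3-hydroxy-2-[8-hydroxy-2,2-dimethyl-5-(3-methylbut-2-en-1-yl)chroman-6-yl]-5-methoxy-8-(2-methylbut-3-en-2-yl)-7-(triisopropylsilyloxy)-4H-chromen-4-one | C=CC(C)(C)c1c(O[Si](C(C)C)(C(C)C)C(C)C)cc(OC)c2c(=O)c(O)c(-c3cc(O)c4c(c3CC=C(C)C)CCC(C)(C)O4)oc12 | intermediate
29 | 3,5-dihydroxy-2-[8-hydroxy-2,2-dimethyl-5-(3-methylbut-2-en-1-yl)chroman-6-yl]-8-(2-methylbut-3-en-2-yl)-7-(triisopropylsilyloxy)-4H-chromen-4-one | C=CC(C)(C)c1c(O[Si](C(C)C)(C(C)C)C(C)C)cc(O)c2c(=O)c(O)c(-c3cc(O)c4c(c3CC=C(C)C)CCC(C)(C)O4)oc12 | intermediate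
30 | Broussoflavonol E, 3,5,7-trihydroxy-2-[8-hydroxy-2,2-dimethyl-5-(3-methylbut-2-en-1-yl)chroman-6-yl]-8-(2-methylbut-3-en-2-yl)-4H-chromen-4-one | C=CC(C)(C)c1c(O)cc(O)c2c(=O)c(O)c(-c3cc(O)c4c(c3CC=C(C)C)CCC(C)(C)O4)oc12 | target

**Step count and risks**

Total step count: 18. Longest linear sequence: 11 steps (steps 8 to 14, then 15 to 18, from 3,4-dihydroxybenzaldehyde); the ring A branch from acid 1 runs over 10 steps.

The three steps most likely to fail:

Step 4. Ring opening of the donor-substituted cyclobutenone may be slower than the thermal 1,3-silyl shift of the siloxyalkyne to a silylketene, and the [2+2] addition may stall at the neopentyl-type alkyne carbon, so that the vinylketene is lost to oligomerisation. The fallback puts the 1,1-dimethylallyl group on a preformed phloroglucinol ring by aromatic Claisen rearrangement. It cannot set out from 5 or 7, since their union is what fails. It replaces steps 1 to 4, sets out from commercial 5-methoxybenzene-1,3-diol F1 and comes back to the route at 12. Mono-O-prenylation of F1 (prenyl bromide, K2CO3, acetone) should give 3-methoxy-5-[(3-methylbut-2-en-1-yl)oxy]phenol F2. Heating F2 (N,N-diethylaniline, 190 °C) should shift the allyl unit with inversion to the ortho carbon between the prenyloxy and the hydroxyl group, giving 5-methoxy-2-(2-methylbut-3-en-2-yl)benzene-1,3-diol F3, to be separated from the isomer formed at the other ortho carbon. The two hydroxyls of F3 are equivalent by symmetry, so monosilylation (TIPSCl, imidazole, DMF) can only give 12.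

Step 13. Oxidative addition and transmetalation at a carbon flanked by two ortho substituents may be slow, protodebromination may compete, and allyl transposition may lead to bond formation at the tertiary terminus. The fallback sets out from 21 and comes back at 22, building the prenyl group in two stages. Stille coupling of 21 with allyltributylstannane (Pd(PPh3)4, toluene, 110 °C), which has no regiochemical ambiguity, should give 8-(methoxymethoxy)-2,2-dimethyl-5-(prop-2-en-1-yl)chromane-6-carbaldehyde F4. Cross-metathesis of F4 with 2-methylbut-2-ene (second-generation Grubbs catalyst, CH2Cl2, 40 °C) should then give 22.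

Step 15. The dianion may be acylated on oxygen without subsequent acyl transfer, or conversion may stay incomplete because both partners are ortho-substituted. The fallback sets out from ketone 15 and aldehyde 22 (step 14 is then not needed) and comes back at 26, replacing the acylation by aldol addition and oxidation. The dianion of 15 (LiN(SiMe3)2, THF, −78 °C) should add to the unhindered aldehyde 22 to give 3-hydroxy-1-[2-hydroxy-6-methoxy-3-(2-methylbut-3-en-2-yl)-4-(triisopropylsilyloxy)phenyl]-2-(methoxymethoxy)-3-[8-(methoxymethoxy)-2,2-dimethyl-5-(3-methylbut-2-en-1-yl)chroman-6-yl]propan-1-one F5 as a mixture of diastereomers. Oxidation of F5 with Dess–Martin periodinane (NaHCO3, CH2Cl2) should give 26, both stereocentres being lost.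

**Further compounds**

F1 | step 4 | 5-methoxybenzene-1,3-diol | COc1cc(O)cc(O)c1
F2 | step 4 | 3-methoxy-5-[(3-methylbut-2-en-1-yl)oxy]phenol | COc1cc(O)cc(OCC=C(C)C)c1
F3 | step 4 | 5-methoxy-2-(2-methylbut-3-en-2-yl)benzene-1,3-diol | C=CC(C)(C)c1c(O)cc(OC)cc1O
F4 | step 13 | 8-(methoxymethoxy)-2,2-dimethyl-5-(prop-2-en-1-yl)chromane-6-carbaldehyde | COCOc1cc(C=O)c(CC=C)c2CCC(C)(C)Oc12
F5 | step 15 | 3-hydroxy-1-[2-hydroxy-6-methoxy-3-(2-methylbut-3-en-2-yl)-4-(triisopropylsilyloxy)phenyl]-2-(methoxymethoxy)-3-[8-(methoxymethoxy)-2,2-dimethyl-5-(3-methylbut-2-en-1-yl)chroman-6-yl]propan-1-one (mixture of diastereomers) | C=CC(C)(C)c1c(O)c(C(=O)C(OCOC)C(O)c2cc(OCOC)c3OC(C)(C)CCc3c2CC=C(C)C)c(OC)cc1O[Si](C(C)C)(C(C)C)C(C)C
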